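## Retrosynthetic overview
1. The last skeletal bond is the ester C–O bond. It joins the secondary OH of a cyclohexanone diol (ring C) to a silyl-protected keto acid that carries the pyranone (ring A).
2. Ring C comes from a stepwise, ionic two-carbon ring expansion of a meso 3-silyloxy-2,4-dimethylcyclobutanone (ring B). The enol silane of pentan-3-one is inserted into one of the two enantiotopic C–C bonds, which forms two C–C bonds, sets four new stereocentres and keeps one.
3. Ring B comes from methylketene and the Z enol silane of propanal.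
4. In the acid, C1 comes from hydroboration/oxidation of a methallyl unit and C3–C4 from a boron anti-aldol with methacrolein. C5–C6 comes from a nickel-catalysed acyl coupling of propanoyl chloride with the 1-bromoethylpyranone.
5. Ring order: ring A (triketone cyclodehydration) in one branch; ring B and then ring C in the other. No ring is formed after the union.

Assumption: silyl groups count as protecting groups, and the ligand enantiomers (BINOL, Ph-BOX) are chosen to give the drawn configurations.

## Route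

Step 1
Reactants: 1 propanal
Product: 2 (Z)-triethyl(prop-1-en-1-yloxy)silane
Conditions: Et3SiOTf, Et3N, CH2Cl2, 0 °C to rt
Reagents that add atoms: triethylsilyl triflate CC[Si](CC)(CC)OS(=O)(=O)C(F)(F)F
Why: Soft enolisation with O-silylation (silyl enol ether formation) gives mainly the Z isomer; no stereocentre is formed.

Step 2
Reactants: 2 (Z)-triethyl(prop-1-en-1-yloxy)silane (3 equiv), 3 propanoyl chloride
Product: 5 meso all-cis (2R,3r,4S)-2,4-dimethyl-3-(triethylsilyloxy)cyclobutan-1-one, via methylketene 4 (not isolated)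
Conditions: Et3N, toluene, 80 °C, 3 added over 6 h
Reagents that add atoms: none
Why: Dehydrochlorination gives methylketene, whose ketene–enol ether [2+2] cycloaddition is faster with the Z enol ether, keeps the cis O/CH3 relation of 2 and places the ketene methyl group cis to the silyloxy group (orthogonal approach), so the achiral all-cis cyclobutanone results.

Step 3
Reactants: 6 pentan-3-one
Product: 7 (Z)-trimethyl(pent-2-en-3-yloxy)silane
Conditions: Me3SiCl, NaI, Et3N, MeCN, rt
Reagents that add atoms: chlorotrimethylsilane C[Si](C)(C)Cl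
Why: Silylation with Me3SiI made in situ under equilibrating conditions (Cazeau–Duboudin enol silane synthesis) gives the thermodynamically preferred Z enol silane; no stereocentre is formed.

Step 4
Reactants: 5 meso all-cis 2,4-dimethyl-3-(triethylsilyloxy)cyclobutan-1-one, 7 (Z)-trimethyl(pent-2-en-3-yloxy)silane
Product: 9 (2R,3R,4R,5R,6R)-3-ethyl-3,5-dihydroxy-2,4,6-trimethylcyclohexan-1-one, via bis-silyl ether 8 (not isolated)
Conditions: TiCl2(OiPr)2/BINOL (20 mol % each, BINOL enantiomer as required for 9), 4 Å MS, CH2Cl2, −78 to −40 °C; then 1 M HCl, THF, 0 °C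
Reagents that add atoms: none
Why: Proposed new method: the chiral tetravalent-titanium Lewis acid binds the ketone of meso 5 and the silyloxy lone pair pushes open one of the two enantiotopic ring bonds at C3 (about 26 kcal/mol of strain is released; the BINOLate pocket selects the C3–C4 bond, so the 2R centre survives unchanged as C6 of 9); silyl transfer then leaves a titanium enolate whose metal also binds the freed formyl oxygen in a six-membered chelate, 7 attacks that aldehyde anti to the pseudo-axial methyl group (chelate, anti-Felkin sense: C5–O cis to C6–CH3 and trans to C4–CH3), and the enolate closes onto the resulting silyloxycarbenium ion through a chair with ethyl and the C2 and C4 methyl groups equatorial and the C3 oxygen axial; the closest known reaction types are the achiral Lewis-acid-promoted stepwise formal [4+2] ring expansion of 3-alkoxycyclobutanones with silyl enol ethers and the chelation-controlled Mukaiyama aldol addition.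

Step 5
Reactants: 6 pentan-3-one, 3 propanoyl chloride
Product: 11 4-methylheptane-3,5-dione, via lithium pent-2-en-3-olate 10 (not isolated)
Conditions: LiN(SiMe3)2 (2.1 equiv), toluene, 0 °C; 3; then 1 M HCl
Reagents that add atoms: none
Why: This is a Claisen-type C-acylation of the ketone enolate in which the second equivalent of base removes the acidic diketone proton and stops further acylation; no stereocentre is formed.

Step 6
Reactants: 11 4-methylheptane-3,5-dione, 12 ethyl acetate
Product: 15 2-ethyl-3,5,6-trimethyl-4H-pyran-4-one, via dilithium dienediolate 13 (not isolated), via 3,5-dimethyloctane-2,4,6-trione 14 (not isolated)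
Conditions: LiN(iPr)2 (3.2 equiv), THF, −78 to 0 °C; 12; 1 M HCl; crude product in conc. H2SO4, 0 °C to rt
Reagents that add atoms: none
Why: Hauser-type acylation of the 1,3-diketone dianion takes place at the more basic terminal carbanion (the two termini of 11 are identical, so only one regioisomer forms), and acid cyclodehydration of the 1,3,5-triketone can give only this 4-pyranone.

Step 7
Reactants: 15 2-ethyl-3,5,6-trimethyl-4H-pyran-4-one
Product: 16 rac-2-(1-bromoethyl)-3,5,6-trimethyl-4H-pyran-4-one
Conditions: NBS, (PhCO2)2 (5 mol %), PhCF3, 85 °C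
Reagents that add atoms: N-bromosuccinimide O=C1CCC(=O)N1Br
Why: In this Wohl–Ziegler bromination the bromine atom abstracts the weakest C–H, the secondary pyranone-conjugated CH2 of the ethyl group, in preference to the primary methyl C–H bonds; the bromide is racemic.

Step 8
Reactants: 16 rac-2-(1-bromoethyl)-3,5,6-trimethyl-4H-pyran-4-one, 3 propanoyl chloride
Product: 17 (S)-2-(3,5,6-trimethyl-4-oxo-4H-pyran-2-yl)pentan-3-one
Conditions: NiCl2(dme) (10 mol %), Ph-BOX (22 mol %) of the handedness that delivers the S ketone, Mn powder (3 equiv), 2,6-dimethylbenzoic acid (0.75 equiv), 3 Å MS, DMA/THF 3:7, 20 °C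
Reagents that add atoms: none
Why: In this nickel-catalysed enantioconvergent reductive acyl cross-coupling both enantiomers of 16 give the same stabilised secondary radical, which the chiral bis(oxazoline) acyl-nickel species captures to set the S centre next to the pyranone, and the base-free medium keeps that centre from epimerising.

Step 9
Reactants: 17 (S)-2-(3,5,6-trimethyl-4-oxo-4H-pyran-2-yl)pentan-3-one, 18 methacrolein
Product: 21 (2S,4S,5R)-5-hydroxy-4,6-dimethyl-2-(3,5,6-trimethyl-4-oxo-4H-pyran-2-yl)hept-6-en-3-one, via E-enol dicyclohexylborinate 19 (not isolated), via boron aldolate 20 (not isolated)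
Conditions: Cy2BCl (2.5 equiv), Et3N (3 equiv), Et2O, 0 °C; 18, −78 to −20 °C; H2O2, MeOH, pH 7 buffer, 0 °C
Reagents that add atoms: none
Why: In this boron-mediated anti-aldol reaction Cy2BCl/Et3N enolises the unhindered ethyl side to the E enol borinate (allylic strain with the pyranone 3-methyl group keeps the doubly activated C–H out of alignment), the chair Zimmerman–Traxler transition state gives the 4,5-anti relation, and the existing centre directs the 2,4-anti relation as in E-boron aldol reactions of alpha-chiral beta-keto imides.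

Step 10
Reactants: 21 the aldol adduct
Product: 22 (2S,4S,5R)-5-(tert-butyldimethylsilyloxy)-4,6-dimethyl-2-(3,5,6-trimethyl-4-oxo-4H-pyran-2-yl)hept-6-en-3-one
Conditions: tBuMe2SiOTf, 2,6-lutidine, CH2Cl2, −78 to 0 °C
Reagents that add atoms: tert-butyldimethylsilyl triflate CC(C)(C)[Si](C)(C)OS(=O)(=O)C(F)(F)F
Why: Silyl triflate silylation of a hindered secondary alcohol with a non-nucleophilic base touches no stereocentre and blocks retro-aldol cleavage in the next steps.

Step 11
Reactants: 22 the silyl ether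
Product: 24 (2S,4S,5S,6S)-5-(tert-butyldimethylsilyloxy)-7-hydroxy-4,6-dimethyl-2-(3,5,6-trimethyl-4-oxo-4H-pyran-2-yl)heptan-3-one, via B-alkyl-9-BBN adduct 23 (not isolated)
Conditions: 9-BBN (2.5 equiv), THF, 0 °C to rt; 30% H2O2, aq NaOAc, 0 °C
Reagents that add atoms: hydrogen peroxide OO
Why: Substrate-controlled Brown hydroboration of a 1,1-disubstituted allylic silyl ether (Still–Barrish model, carbinol H eclipsing the alkene and the borane anti to the chain) sets the new methyl centre anti to the silyloxy group, and the bulky borane reaches the terminal alkene faster than the doubly alpha-branched ketone.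

Step 12
Reactants: 24 the primary alcohol
Product: 26 (2R,3R,4S,6S)-3-(tert-butyldimethylsilyloxy)-2,4-dimethyl-5-oxo-6-(3,5,6-trimethyl-4-oxo-4H-pyran-2-yl)heptanoic acid, via aldehyde 25 (not isolated)
Conditions: TEMPO (20 mol %), PhI(OAc)2 (2.5 equiv), MeCN/pH 7 buffer, rt
Reagents that add atoms: water O
Why: The oxoammonium (TEMPO/PhI(OAc)2) oxidation runs through the aldehyde hydrate to the acid at near-neutral pH, so none of the alpha-carbonyl stereocentres epimerises.

Step 13
Reactants: 26 the acid, 9 the cyclohexanone diol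
Product: 28 (1R,2R,3R,4R,6R)-3-ethyl-3-hydroxy-2,4,6-trimethyl-5-oxocyclohexyl ester of 26, via mixed anhydride 27 (not isolated)
Conditions: 2,4,6-Cl3C6H2COCl, Et3N, toluene, rt; then 9, DMAP, toluene, rt
Reagents that add atoms: none
Why: In this Yamaguchi esterification the DMAP-activated mixed anhydride acylates only the equatorial secondary OH of 9 (the tertiary OH is inert), no stereocentre changes, and any ester from the minor enantiomer of 9 is a separable diastereomer.

Step 14
Reactants: 28 the silyl-protected ester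
Product: 29 the target CNP0260549.2
Conditions: HF·pyridine, pyridine, THF, 0 °C to rt
Reagents that add atoms: none
Why: Fluoride-mediated desilylation in a buffered, weakly acidic medium frees the side-chain alcohol without elimination or retro-aldol cleavage of the beta-acyloxy and beta-hydroxy ketone units.

## Compound list
1 | propanal | CCC=O | starting material
2 | (Z)-triethyl(prop-1-en-1-yloxy)silane | C/C=C\O[Si](CC)(CC)CC | intermediate
3 | propanoyl chloride | CCC(=O)Cl | starting material
4 | methylketene | CC=C=O | intermediate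
5 | meso all-cis (2R,3r,4S)-2,4-dimethyl-3-(triethylsilyloxy)cyclobutan-1-one | C[C@H]1C(=O)[C@@H](C)[C@H]1O[Si](CC)(CC)CC | intermediate
6 | pentan-3-one | CCC(=O)CC | starting material
7 | (Z)-trimethyl(pent-2-en-3-yloxy)silane | C/C=C(\O[Si](C)(C)C)CC | intermediate
8 | (2R,3R,4R,5R,6R)-3-ethyl-2,4,6-trimethyl-5-(triethylsilyloxy)-3-(trimethylsilyloxy)cyclohexan-1-one | CC[C@@]1(O[Si](C)(C)C)[C@H](C)[C@@H](O[Si](CC)(CC)CC)[C@@H](C)C(=O)[C@@H]1C | intermediate
9 | (2R,3R,4R,5R,6R)-3-ethyl-3,5-dihydroxy-2,4,6-trimethylcyclohexan-1-one | CC[C@@]1(O)[C@H](C)[C@@H](O)[C@@H](C)C(=O)[C@@H]1C | intermediate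
10 | lithium pent-2-en-3-olate | CC=C([O-])CC.[Li+] | intermediate
11 | 4-methylheptane-3,5-dione | CCC(=O)C(C)C(=O)CC | intermediate
12 | ethyl acetate | CCOC(C)=O | starting material
13 | dilithium 4-methylhepta-2,4-diene-3,5-diolate | CC=C([O-])C(C)=C([O-])CC.[Li+].[Li+] | intermediate
14 | 3,5-dimethyloctane-2,4,6-trione | CCC(=O)C(C)C(=O)C(C)C(C)=O | intermediate
15 | 2-ethyl-3,5,6-trimethyl-4H-pyran-4-one | CCc1oc(C)c(C)c(=O)c1C | intermediate
16 | rac-2-(1-bromoethyl)-3,5,6-trimethyl-4H-pyran-4-one | CC(Br)c1oc(C)c(C)c(=O)c1C | intermediate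
17 | (S)-2-(3,5,6-trimethyl-4-oxo-4H-pyran-2-yl)pentan-3-one | CCC(=O)[C@@H](C)c1oc(C)c(C)c(=O)c1C | intermediate
18 | methacrolein | C=C(C)C=O | starting material
19 | E-enol dicyclohexylborinate of 17 | C/C=C(/OB(C1CCCCC1)C1CCCCC1)[C@@H](C)c1oc(C)c(C)c(=O)c1C | intermediate
20 | dicyclohexylboron aldolate of 21 | C=C(C)[C@H](OB(C1CCCCC1)C1CCCCC1)[C@H](C)C(=O)[C@@H](C)c1oc(C)c(C)c(=O)c1C | intermediate
21 | (2S,4S,5R)-5-hydroxy-4,6-dimethyl-2-(3,5,6-trimethyl-4-oxo-4H-pyran-2-yl)hept-6-en-3-one | C=C(C)[C@H](O)[C@H](C)C(=O)[C@@H](C)c1oc(C)c(C)c(=O)c1C | intermediate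
22 | (2S,4S,5R)-5-(tert-butyldimethylsilyloxy)-4,6-dimethyl-2-(3,5,6-trimethyl-4-oxo-4H-pyran-2-yl)hept-6-en-3-one | C=C(C)[C@H](O[Si](C)(C)C(C)(C)C)[C@H](C)C(=O)[C@@H](C)c1oc(C)c(C)c(=O)c1C | intermediate
23 | B-alkyl-9-BBN adduct of 22 | C1CC2CCCC(C1)B2C[C@H](C)[C@H](O[Si](C)(C)C(C)(C)C)[C@H](C)C(=O)[C@@H](C)c1oc(C)c(C)c(=O)c1C | intermediate
24 | (2S,4S,5S,6S)-5-(tert-butyldimethylsilyloxy)-7-hydroxy-4,6-dimethyl-2-(3,5,6-trimethyl-4-oxo-4H-pyran-2-yl)heptan-3-one | OC[C@H](C)[C@H](O[Si](C)(C)C(C)(C)C)[C@H](C)C(=O)[C@@H](C)c1oc(C)c(C)c(=O)c1C | intermediate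
25 | (2R,3S,4S,6S)-3-(tert-butyldimethylsilyloxy)-2,4-dimethyl-5-oxo-6-(3,5,6-trimethyl-4-oxo-4H-pyran-2-yl)heptanal | O=C[C@H](C)[C@H](O[Si](C)(C)C(C)(C)C)[C@H](C)C(=O)[C@@H](C)c1oc(C)c(C)c(=O)c1C | intermediate
26 | (2R,3R,4S,6S)-3-(tert-butyldimethylsilyloxy)-2,4-dimethyl-5-oxo-6-(3,5,6-trimethyl-4-oxo-4H-pyran-2-yl)heptanoic acid | OC(=O)[C@H](C)[C@H](O[Si](C)(C)C(C)(C)C)[C@H](C)C(=O)[C@@H](C)c1oc(C)c(C)c(=O)c1C | intermediate
27 | mixed anhydride of 26 with 2,4,6-trichlorobenzoic acid | Clc1cc(Cl)c(C(=O)OC(=O)[C@H](C)[C@H](O[Si](C)(C)C(C)(C)C)[C@H](C)C(=O)[C@@H](C)c2oc(C)c(C)c(=O)c2C)c(Cl)c1 | intermediate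
28 | (1R,2R,3R,4R,6R)-3-ethyl-3-hydroxy-2,4,6-trimethyl-5-oxocyclohexyl ester of 26 | CC[C@@]1(O)[C@H](C)[C@@H](OC(=O)[C@H](C)[C@H](O[Si](C)(C)C(C)(C)C)[C@H](C)C(=O)[C@@H](C)c2oc(C)c(C)c(=O)c2C)[C@@H](C)C(=O)[C@@H]1C | intermediate
29 | CNP0260549.2, (1R,2R,3R,4R,6R)-3-ethyl-3-hydroxy-2,4,6-trimethyl-5-oxocyclohexyl (2R,3R,4S,6S)-3-hydroxy-2,4-dimethyl-5-oxo-6-(3,5,6-trimethyl-4-oxo-4H-pyran-2-yl)heptanoate | CC[C@@]1(O)[C@H](C)[C@@H](OC(=O)[C@H](C)[C@H](O)[C@H](C)C(=O)[C@@H](C)c2oc(C)c(C)c(=O)c2C)[C@@H](C)C(=O)[C@@H]1C | target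

## Step count and risks
Total step count: 14. Longest linear sequence: 10 (steps 5 to 14, from pentan-3-one). One protecting group is carried on the side chain; the silyl groups of the ring branch are consumed in the ring expansion.

**Risk 1, step 4 (the new ring expansion).**
- Addition through a non-chelated, Felkin-type ion pair would give the C6-epimeric series.
- The catalyst may discriminate poorly between the two enantiotopic bonds.
- The ring-opened species may oligomerise, or silanol may be lost to give an enone.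

The fallback is an acyclic aldol route built from known chemistry. It sets out from 1, 6 and 26 and comes back at 28. L-Proline-catalysed self-aldol of 1 gives (2S,3S)-3-hydroxy-2-methylpentanal F1, and Et3SiCl/imidazole gives (2S,3S)-2-methyl-3-(triethylsilyloxy)pentanal F2. The E-dicyclohexylboron enolate of 6 adds in the anti, Felkin sense to give (4R,5R,6R,7S)-5-hydroxy-4,6-dimethyl-7-(triethylsilyloxy)nonan-3-one F3. Yamaguchi esterification with 26 gives the 7-triethylsilyloxy nonanone ester F4, and PPTS in MeOH removes only the triethylsilyl group to give the 7-hydroxy nonanone ester F5. Dess–Martin oxidation gives the (4R,6R)-4,6-dimethyl-3,7-dioxononan-5-yl ester F6, in which C5 is no longer a stereocentre. Intramolecular aldol addition on neutral alumina then closes ring C to 28.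

**Risk 2, step 8 (nickel coupling).** The method is established for secondary benzylic chlorides. The pyranonyl bromide may homocouple, bind nickel through its carbonyl group, or give low ee.

The fallback sets the stereocentre by asymmetric hydroformylation instead of cross-coupling. It sets out from 16 and comes back at 17. DBU elimination gives 2-ethenyl-3,5,6-trimethyl-4H-pyran-4-one F7. Branched-selective asymmetric hydroformylation (Rh(acac)(CO)2, (S,R)-BINAPHOS, CO/H2) gives (S)-2-(3,5,6-trimethyl-4-oxo-4H-pyran-2-yl)propanal F8, which is used at once. EtMgBr at −78 °C gives 2-(3,5,6-trimethyl-4-oxo-4H-pyran-2-yl)pentan-3-ol F9, and Dess–Martin oxidation gives 17.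

**Risk 3, step 11 (hydroboration next to a ketone and a pyranone).** The ketone may be reduced competitively.

The fallback accepts the reduction and restores the oxidation level afterwards. It sets out from 22 and comes back at 26. Excess 9-BBN at 40 °C followed by H2O2/NaOAc gives the 3,7-diol F10 with the same anti selectivity at the new methyl centre. Dess–Martin oxidation of both alcohols gives keto aldehyde 25, and Pinnick oxidation (NaClO2, NaH2PO4, 2-methyl-2-butene) gives 26.

## Further compounds
F1 | step 4 | (2S,3S)-3-hydroxy-2-methylpentanal | CC[C@H](O)[C@H](C)C=O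
F2 | step 4 | (2S,3S)-2-methyl-3-(triethylsilyloxy)pentanal | CC[C@H](O[Si](CC)(CC)CC)[C@H](C)C=O
F3 | step 4 | (4R,5R,6R,7S)-5-hydroxy-4,6-dimethyl-7-(triethylsilyloxy)nonan-3-one | CC[C@H](O[Si](CC)(CC)CC)[C@H](C)[C@@H](O)[C@@H](C)C(=O)CC
F4 | step 4 | 7-triethylsilyloxy nonanone ester | CC[C@H](O[Si](CC)(CC)CC)[C@H](C)[C@@H](OC(=O)[C@H](C)[C@H](O[Si](C)(C)C(C)(C)C)[C@H](C)C(=O)[C@@H](C)c1oc(C)c(C)c(=O)c1C)[C@@H](C)C(=O)CC
F5 | step 4 | 7-hydroxy nonanone ester | CC[C@H](O)[C@H](C)[C@@H](OC(=O)[C@H](C)[C@H](O[Si](C)(C)C(C)(C)C)[C@H](C)C(=O)[C@@H](C)c1oc(C)c(C)c(=O)c1C)[C@@H](C)C(=O)CC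
F6 | step 4 | (4R,6R)-4,6-dimethyl-3,7-dioxononan-5-yl ester | CCC(=O)[C@H](C)C(OC(=O)[C@H](C)[C@H](O[Si](C)(C)C(C)(C)C)[C@H](C)C(=O)[C@@H](C)c1oc(C)c(C)c(=O)c1C)[C@@H](C)C(=O)CC
F7 | step 8 | 2-ethenyl-3,5,6-trimethyl-4H-pyran-4-one | C=Cc1oc(C)c(C)c(=O)c1C
F8 | step 8 | (S)-2-(3,5,6-trimethyl-4-oxo-4H-pyran-2-yl)propanal | O=C[C@@H](C)c1oc(C)c(C)c(=O)c1C
F9 | step 8 | 2-(3,5,6-trimethyl-4-oxo-4H-pyran-2-yl)pentan-3-ol | CCC(O)[C@@H](C)c1oc(C)c(C)c(=O)c1C
F10 | step 11 | 3,7-diol | OC[C@H](C)[C@H](O[Si](C)(C)C(C)(C)C)[C@H](C)C(O)[C@@H](C)c1oc(C)c(C)c(=O)c1C
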